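**Plan**

- Retrosynthetic cuts, in order: the two C4–O bonds, back to the C4 methylene groups of a 6,6'-linked bis(2,3-cis-flavan-3-ol) with one 3-O-tert-butyl carbonate and one free 3'-hydroxyl; the C6–C6' biaryl bond, back to a 6-bromo carbonate half and a 6-boronate hydroxyl half from one monomer; then, in the monomer, the C3 oxygen, the C3=C4 bond and the O1–C2 ether bond.
- Forward: ring A comes from 2,3,4-trihydroxybenzaldehyde and ring B arrives with a cinnamyl carbonate. Ring C is closed by metathesis and oxygenated at C3. The monomer is divided, one part acylated and the other borylated, the halves are joined by Suzuki coupling, and C4 and C4' are oxygenated last in one operation.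
- Stereochemistry: C2 from an iridium phosphoramidite catalyst; C3 from C2 by hydride delivery to the flavan-3-one anti to the aryl group; C4 of the cis half from C3 through the carbonate tether; C4' of the trans half from C3' by anti attack of water.
- Enabling feature: each C4 is a CH2 benzylic to ring A (ortho to O1, para to the C7 oxygen) and adjacent to the oxygen-bearing C3. The two C4 carbinols differ only in lying cis to the C3 oxygen in one ring C and trans in the other, which are the outcomes of internal and external capture of the same kind of C4 cation.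

Key step: step 16

Assumption: in step 8 the phosphoramidite antipode is taken to be the one whose iridacycle gives the (S)-configured aryl allyl ether. This is to be fixed beforehand in a model run with phenol and carbonate 9; both antipodes of the ligand are available.

**Route**

Step 1
Reactants: 1 2,3,4-trihydroxybenzaldehyde
Product: 2 2,3,4-tris(benzyloxy)benzaldehyde
Conditions: BnBr (3.6 equiv), K2CO3, DMF, 60 °C, argon
Reagents that add atoms: benzyl bromide, BrCc1ccccc1
Why: Williamson etherification of all three phenols, the excess of halide also alkylating the hydrogen-bonded 2-OH, with air excluded to protect the pyrogallol unit.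

Step 2
Reactants: 2 2,3,4-tris(benzyloxy)benzaldehyde
Product: 3 2,3,4-tris(benzyloxy)-5-bromobenzaldehyde
Conditions: NBS (1.05 equiv), DMF, 0 °C to rt, dark
Reagents that add atoms: N-bromosuccinimide, O=C1CCC(=O)N1Br
Why: Electrophilic aromatic bromination goes to C5, which is para to the 2-benzyloxy group, ortho to the 4-benzyloxy group and meta to the formyl group, whereas C6 is ortho to the formyl group and activated only by the twisted 3-benzyloxy group.

Step 3
Reactants: 3 2,3,4-tris(benzyloxy)-5-bromobenzaldehyde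
Product: 4 3,4-bis(benzyloxy)-5-bromo-2-hydroxybenzaldehyde
Conditions: MgBr2·OEt2 (3 equiv), toluene–Et2O, 80 °C
Reagents that add atoms: none
Why: Chelation-controlled ortho-debenzylation, in which magnesium held between the formyl oxygen and the neighbouring ether oxygen exposes only that benzyl group to bromide, so the other two benzyl ethers and the aryl bromide stay.

Step 4
Reactants: 4 3,4-bis(benzyloxy)-5-bromo-2-hydroxybenzaldehyde
Product: 5 2,3-bis(benzyloxy)-4-bromo-6-ethenylphenol
Conditions: Ph3PCH3Br (3 equiv), KOt-Bu (3 equiv), THF, 0 °C to rt, argon, degassed solvents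
Reagents that add atoms: methyltriphenylphosphonium bromide, C[P+](c1ccccc1)(c1ccccc1)c1ccccc1.[Br-]
Why: Wittig methylenation of the salicylaldehyde carbonyl, the excess ylide first forming the phenoxide, which still reacts at the aldehyde as is usual in the preparation of 2-vinylphenols.

Step 5
Reactants: 6 4-(benzyloxy)benzaldehyde
Product: 7 ethyl (E)-3-[4-(benzyloxy)phenyl]prop-2-enoate
Conditions: Ph3P=CHCO2Et (1.2 equiv), toluene, 80 °C
Reagents that add atoms: ethyl (triphenylphosphoranylidene)acetate, CCOC(=O)C=P(c1ccccc1)(c1ccccc1)c1ccccc1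
Why: Wittig olefination with a stabilised ylide gives the E-cinnamate.

Step 6
Reactants: 7 ethyl (E)-3-[4-(benzyloxy)phenyl]prop-2-enoate
Product: 8 (E)-3-[4-(benzyloxy)phenyl]prop-2-en-1-ol
Conditions: i-Bu2AlH (2.5 equiv), CH2Cl2, −78 to 0 °C
Reagents that add atoms: none
Why: 1,2-Reduction of the enoate by the aluminium hydride gives the allylic alcohol without touching the alkene or the benzyl ether.

Step 7
Reactants: 8 (E)-3-[4-(benzyloxy)phenyl]prop-2-en-1-ol
Product: 9 (E)-3-[4-(benzyloxy)phenyl]prop-2-en-1-yl methyl carbonate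
Conditions: ClCO2Me, pyridine, CH2Cl2, 0 °C
Reagents that add atoms: methyl chloroformate, COC(=O)Cl
Why: Acylation of the primary allylic alcohol installs the carbonate leaving group needed for allylic substitution.

Step 8
Reactants: 5 2,3-bis(benzyloxy)-4-bromo-6-ethenylphenol; 9 (E)-3-[4-(benzyloxy)phenyl]prop-2-en-1-yl methyl carbonate
Product: 10 2,3-bis(benzyloxy)-4-{[(1S)-1-[4-(benzyloxy)phenyl]prop-2-en-1-yl]oxy}-1-bromo-5-ethenylbenzene
Conditions: LiN(SiMe3)2 (1.0 equiv), THF, −78 to 0 °C; then 9 (1.2 equiv), [Ir(cod)Cl]2 (2 mol%), O,O'-(1,1'-binaphthyl-2,2'-diyl) N,N-bis(1-phenylethyl)phosphoramidite (4 mol%, antipode as in the assumption, catalyst pre-activated with n-PrNH2), THF, 50 °C, argon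
Reagents that add atoms: none
Why: Iridium-catalysed asymmetric allylic etherification, in which the aryloxide attacks the substituted terminus of the allyl iridium intermediate, forms the O1–C2 bond as the branched ether and sets C2 under catalyst control, the aryl bromide being inert to the iridium catalyst.

Step 9
Reactants: 10 the (S)-aryl allyl ether of step 8
Product: 11 (2S)-7,8-bis(benzyloxy)-2-[4-(benzyloxy)phenyl]-6-bromo-2H-chromene
Conditions: second-generation Grubbs catalyst RuCl2(=CHPh)(PCy3)(H2IMes) (5 mol%), CH2Cl2, 40 °C, argon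
Reagents that add atoms: none
Why: Ring-closing metathesis between the styrene and the vinyl group of the adjacent allyl ether closes the six-membered ring C with loss of ethene and leaves C2 untouched.

Step 10
Reactants: 11 (2S)-7,8-bis(benzyloxy)-2-[4-(benzyloxy)phenyl]-6-bromo-2H-chromene
Product: 13 (2R,3S)-7,8-bis(benzyloxy)-2-[4-(benzyloxy)phenyl]-6-bromochroman-3-ol, via alkylborane 12 (not isolated)
Conditions: BH3·THF (3 equiv), THF, 0 °C to rt; then aq. NaOH, H2O2, 0 °C
Reagents that add atoms: hydrogen peroxide, OO; borane–tetrahydrofuran, B.C1CCOC1 (boron of 12 only)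
Why: Hydroboration–oxidation of the styrene-type C3=C4 bond puts boron at C3 on the face opposite to the C2 aryl group and oxidation occurs with retention, as known for flav-3-enes; the C3 configuration is provisional since step 11 erases it, and C2 keeps its place in space (its descriptor changes from S to R only because C3 now outranks the aryl group).

Step 11
Reactants: 13 (2R,3S)-7,8-bis(benzyloxy)-2-[4-(benzyloxy)phenyl]-6-bromochroman-3-ol
Product: 14 (2R)-7,8-bis(benzyloxy)-2-[4-(benzyloxy)phenyl]-6-bromochroman-3-one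
Conditions: Dess–Martin periodinane, wet CH2Cl2, rt
Reagents that add atoms: none
Why: Dess–Martin oxidation under non-basic conditions gives the flavan-3-one without epimerising the benzylic C2 centre, as known for benzylated catechin.

Step 12
Reactants: 14 (2R)-7,8-bis(benzyloxy)-2-[4-(benzyloxy)phenyl]-6-bromochroman-3-one
Product: 15 (2R,3R)-7,8-bis(benzyloxy)-2-[4-(benzyloxy)phenyl]-6-bromochroman-3-ol
Conditions: LiBH(s-Bu)3, LiBr, THF, −78 °C
Reagents that add atoms: none
Why: The bulky borohydride attacks the carbonyl from the face opposite to the equatorial C2 aryl group, so the new hydroxyl is axial and cis to the aryl group (3R), the known way from flavan-3-ones to the 2,3-cis series.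

Step 13
Reactants: 15 (2R,3R)-7,8-bis(benzyloxy)-2-[4-(benzyloxy)phenyl]-6-bromochroman-3-ol
Product: 16 tert-butyl (2R,3R)-7,8-bis(benzyloxy)-2-[4-(benzyloxy)phenyl]-6-bromochroman-3-yl carbonate
Conditions: Boc2O (1.5 equiv), DMAP (0.2 equiv), Et3N, CH2Cl2, rt
Reagents that add atoms: di-tert-butyl dicarbonate, CC(C)(C)OC(=O)OC(=O)OC(C)(C)C
Why: DMAP-catalysed O-acylation of the only hydroxyl group, carried out on the monomer so that the two C3 oxygens of the later dimer are differentiated without a statistical step.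

Step 14
Reactants: 15 (2R,3R)-7,8-bis(benzyloxy)-2-[4-(benzyloxy)phenyl]-6-bromochroman-3-ol
Product: 17 (2R,3R)-7,8-bis(benzyloxy)-2-[4-(benzyloxy)phenyl]-6-(4,4,5,5-tetramethyl-1,3,2-dioxaborolan-2-yl)chroman-3-ol
Conditions: B2pin2 (1.3 equiv), PdCl2(dppf) (5 mol%), KOAc (3 equiv), 1,4-dioxane, 85 °C, argon
Reagents that add atoms: bis(pinacolato)diboron, CC1(C)OB(OC1(C)C)B1OC(C)(C)C(C)(C)O1
Why: Miyaura borylation of the aryl bromide, in which the weak acetate base leaves the free secondary hydroxyl, the benzyl ethers and the stereocentres untouched.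

Step 15
Reactants: 16 the 6-bromo tert-butyl carbonate of step 13; 17 the 6-boronate of step 14
Product: 18 tert-butyl (2R,2'R,3R,3'R)-7,7',8,8'-tetrakis(benzyloxy)-2,2'-bis[4-(benzyloxy)phenyl]-3'-hydroxy-6,6'-bichroman-3-yl carbonate
Conditions: 16 (1.0 equiv), 17 (1.1 equiv), Pd(OAc)2 (5 mol%), SPhos (10 mol%), K3PO4 (3 equiv), toluene–H2O (10:1), 70 °C, argon
Reagents that add atoms: none
Why: Suzuki–Miyaura coupling (zerovalent palladium formed in situ) joins C6 of the carbonate half to C6' of the hydroxyl half, each aryl partner carrying only one ortho substituent at the new bond so that no stable axis arises; the tert-butyl carbonate of a secondary alcohol should resist the phosphate base, and the minor enantiomer of either monomer ends up in a separable diastereomer, which should raise the enantiomeric purity of 18.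

Step 16
Reactants: 18 the mono-tert-butyl carbonate of step 15
Product: 21 hexabenzyl 6,6'-biflavan carrying a 3,4-cis cyclic carbonate (2R,3S,4R) in one half plus a 3,4-trans diol (2'R,3'R,4'S) in the other, via half-oxidised cyclic carbonate 19 (not isolated), via half-oxidised trans-diol tert-butyl carbonate 20 (not isolated)
Conditions: DDQ (20 mol%), reticulated vitreous carbon anode, Pt wire cathode, undivided cell, LiClO4 (0.1 M), 2,6-di-tert-butylpyridine (1 equiv), MeCN–CH2Cl2 (4:1), H2O (20 equiv), 0 °C, anode held at the DDQH2/DDQ potential read from a voltammogram of the mixture, about 4 F/mol (more if DDQ is partly reduced at the cathode)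
Reagents that add atoms: water, O
Why: Proposed new method: DDQ, kept at a low stationary concentration and re-formed from its hydroquinone at the anode, takes a hydride from the pseudo-axial C4–H of each ring C through a charge-transfer complex with the trioxygenated ring A and gives a C4 cation stabilised by O1 and the C7 oxygen; the closest known reactions are the DDQ-mediated C4 oxygenation of benzylated flavan-3-ols with external oxygen nucleophiles, the anodic recycling of DDQ in benzylic C–H oxidation, and the capture of carbocations by tert-butyl carbonates as in iodocarbonate cyclisation. In the carbonate half the Boc carbonyl oxygen closes the five-membered 1,3-dioxolan-2-one by 5-exo-trig attack on C4 and the tert-butyl group leaves as isobutene, so the ring can only be cis-fused and the new C4–O bond lies on the face of the C3 oxygen (4R). In the other half water adds axially to the half-chair cation (2-aryl equatorial, 3-OH axial) anti to the axial hydroxyl, or opens a transient 3,4-epoxide with inversion, and either path gives the 3,4-trans diol (4'S). Selectivity for C4 over C2 and over the OCH2Ph groups rests on the anode potential being set at the DDQ couple, below the oxidation onset of every arene in 18, and on hydride loss being fastest where the C–H bond overlaps with the most electron-rich ring. Over-oxidation to a 4-ketone should be held back because the C4–H left in the trans diol is pseudo-equatorial, the one in the carbonate sits on a carbon bearing an acylated oxygen, and the charge is limited.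

Step 17
Reactants: 21 the cyclic carbonate/trans-diol of step 16
Product: 22 (2R,2'R,3R,3'R,4R,4'S)-7,7',8,8'-tetrakis(benzyloxy)-2,2'-bis[4-(benzyloxy)phenyl]-6,6'-bichromane-3,3',4,4'-tetraol
Conditions: K2CO3 (0.2 equiv), MeOH–THF, 0 °C to rt
Reagents that add atoms: none
Why: Base-catalysed methanolysis of the five-membered cyclic carbonate frees the cis-diol; only C(=O)–O bonds break, so no stereocentre is touched.

Step 18
Reactants: 22 the hexabenzyl tetraol of step 17
Product: 23 (2R,2'R,3R,3'R,4R,4'S)-2,2'-bis(4-hydroxyphenyl)-6,6'-bichromane-3,3',4,4',7,7',8,8'-octol (CNP0121763.1)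
Conditions: H2 (1 atm), Pd(OH)2/C, THF–MeOH, rt; filtration and evaporation under argon
Reagents that add atoms: none
Why: Hydrogenolysis of the six aryl benzyl ethers under neutral conditions, where the free C4 carbinols and the O1–C2 bonds are poorer leaving groups and should survive if acid is excluded and the reaction is stopped at the uptake for six benzyl groups.

**Compound list**

1 | 2,3,4-trihydroxybenzaldehyde | O=Cc1ccc(O)c(O)c1O | starting material
2 | 2,3,4-tris(benzyloxy)benzaldehyde | O=Cc1ccc(OCc2ccccc2)c(OCc2ccccc2)c1OCc1ccccc1 | intermediate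
3 | 2,3,4-tris(benzyloxy)-5-bromobenzaldehyde | O=Cc1cc(Br)c(OCc2ccccc2)c(OCc2ccccc2)c1OCc1ccccc1 | intermediate
4 | 3,4-bis(benzyloxy)-5-bromo-2-hydroxybenzaldehyde | O=Cc1cc(Br)c(OCc2ccccc2)c(OCc2ccccc2)c1O | intermediate
5 | 2,3-bis(benzyloxy)-4-bromo-6-ethenylphenol | C=Cc1cc(Br)c(OCc2ccccc2)c(OCc2ccccc2)c1O | intermediate
6 | 4-(benzyloxy)benzaldehyde | O=Cc1ccc(OCc2ccccc2)cc1 | starting material
7 | ethyl (E)-3-[4-(benzyloxy)phenyl]prop-2-enoate | CCOC(=O)/C=C/c1ccc(OCc2ccccc2)cc1 | intermediate
8 | (E)-3-[4-(benzyloxy)phenyl]prop-2-en-1-ol | OC/C=C/c1ccc(OCc2ccccc2)cc1 | intermediate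
9 | (E)-3-[4-(benzyloxy)phenyl]prop-2-en-1-yl methyl carbonate | COC(=O)OC/C=C/c1ccc(OCc2ccccc2)cc1 | intermediate
10 | 2,3-bis(benzyloxy)-4-{[(1S)-1-[4-(benzyloxy)phenyl]prop-2-en-1-yl]oxy}-1-bromo-5-ethenylbenzene | c1ccccc1COc1ccc(cc1)[C@H](C=C)Oc1c(C=C)cc(Br)c(OCc2ccccc2)c1OCc1ccccc1 | intermediate
11 | (2S)-7,8-bis(benzyloxy)-2-[4-(benzyloxy)phenyl]-6-bromo-2H-chromene | c1ccccc1COc1ccc(cc1)[C@H]1Oc2c(C=C1)cc(Br)c(OCc3ccccc3)c2OCc2ccccc2 | intermediate
12 | 7,8-bis(benzyloxy)-2-[4-(benzyloxy)phenyl]-6-bromochromane with a BH2 group at C3 trans to the C2 aryl group (same arrangement in space as 13) | c1ccccc1COc1ccc(cc1)[C@H]1Oc2c(cc(Br)c(OCc3ccccc3)c2OCc2ccccc2)C[C@@H]1B | intermediate (not isolated)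
13 | (2R,3S)-7,8-bis(benzyloxy)-2-[4-(benzyloxy)phenyl]-6-bromochroman-3-ol (2,3-trans) | c1ccccc1COc1ccc(cc1)[C@H]1Oc2c(cc(Br)c(OCc3ccccc3)c2OCc2ccccc2)C[C@@H]1O | intermediate
14 | (2R)-7,8-bis(benzyloxy)-2-[4-(benzyloxy)phenyl]-6-bromochroman-3-one | c1ccccc1COc1ccc(cc1)[C@H]1Oc2c(cc(Br)c(OCc3ccccc3)c2OCc2ccccc2)CC1=O | intermediate
15 | (2R,3R)-7,8-bis(benzyloxy)-2-[4-(benzyloxy)phenyl]-6-bromochroman-3-ol (2,3-cis) | c1ccccc1COc1ccc(cc1)[C@H]1Oc2c(cc(Br)c(OCc3ccccc3)c2OCc2ccccc2)C[C@H]1O | intermediate
16 | tert-butyl (2R,3R)-7,8-bis(benzyloxy)-2-[4-(benzyloxy)phenyl]-6-bromochroman-3-yl carbonate | c1ccccc1COc1ccc(cc1)[C@H]1Oc2c(cc(Br)c(OCc3ccccc3)c2OCc2ccccc2)C[C@H]1OC(=O)OC(C)(C)C | intermediate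
17 | (2R,3R)-7,8-bis(benzyloxy)-2-[4-(benzyloxy)phenyl]-6-(4,4,5,5-tetramethyl-1,3,2-dioxaborolan-2-yl)chroman-3-ol | c1ccccc1COc1ccc(cc1)[C@H]1Oc2c(cc(B3OC(C)(C)C(C)(C)O3)c(OCc3ccccc3)c2OCc2ccccc2)C[C@H]1O | intermediate
18 | tert-butyl (2R,2'R,3R,3'R)-7,7',8,8'-tetrakis(benzyloxy)-2,2'-bis[4-(benzyloxy)phenyl]-3'-hydroxy-6,6'-bichroman-3-yl carbonate | c1ccccc1COc1ccc(cc1)[C@H]1Oc2c(cc(-c3cc4c(c(OCc5ccccc5)c3OCc3ccccc3)O[C@H](c3ccc(OCc5ccccc5)cc3)[C@H](O)C4)c(OCc3ccccc3)c2OCc2ccccc2)C[C@H]1OC(=O)OC(C)(C)C | intermediate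
19 | hexabenzyl 6,6'-biflavan with a 3,4-cis-fused cyclic carbonate in one half (2R,3S,4R) and an unchanged 2,3-cis-flavan-3-ol in the other (2'R,3'R) | c1ccccc1COc1ccc(cc1)[C@H]1Oc2c(cc(-c3cc4c(c(OCc5ccccc5)c3OCc3ccccc3)O[C@H](c3ccc(OCc5ccccc5)cc3)[C@H](O)C4)c(OCc3ccccc3)c2OCc2ccccc2)[C@@H](OC(=O)O3)[C@H]13 | intermediate (not isolated)
20 | hexabenzyl 6,6'-biflavan with the 3-O-tert-butyl carbonate and C4 methylene kept in one half (2R,3R) and a 3,4-trans diol in the other (2'R,3'R,4'S) | c1ccccc1COc1ccc(cc1)[C@H]1Oc2c(cc(-c3cc4c(c(OCc5ccccc5)c3OCc3ccccc3)O[C@H](c3ccc(OCc5ccccc5)cc3)[C@H](O)[C@H]4O)c(OCc3ccccc3)c2OCc2ccccc2)C[C@H]1OC(=O)OC(C)(C)C | intermediate (not isolated)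
21 | hexabenzyl 6,6'-biflavan with a 3,4-cis-fused cyclic carbonate in one half (2R,3S,4R; aryl, O3 and O4 all cis; the C3 descriptor differs from that of the diol by priority only) and a 2,3-cis-3,4-trans diol in the other (2'R,3'R,4'S) | c1ccccc1COc1ccc(cc1)[C@H]1Oc2c(cc(-c3cc4c(c(OCc5ccccc5)c3OCc3ccccc3)O[C@H](c3ccc(OCc5ccccc5)cc3)[C@H](O)[C@H]4O)c(OCc3ccccc3)c2OCc2ccccc2)[C@@H](OC(=O)O3)[C@H]13 | intermediate
22 | (2R,2'R,3R,3'R,4R,4'S)-7,7',8,8'-tetrakis(benzyloxy)-2,2'-bis[4-(benzyloxy)phenyl]-6,6'-bichromane-3,3',4,4'-tetraol | c1ccccc1COc1ccc(cc1)[C@H]1Oc2c(cc(-c3cc4c(c(OCc5ccccc5)c3OCc3ccccc3)O[C@H](c3ccc(OCc5ccccc5)cc3)[C@H](O)[C@H]4O)c(OCc3ccccc3)c2OCc2ccccc2)[C@@H](O)[C@H]1O | intermediate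
23 | (2R,2'R,3R,3'R,4R,4'S)-2,2'-bis(4-hydroxyphenyl)-6,6'-bichromane-3,3',4,4',7,7',8,8'-octol | Oc1ccc([C@H]2Oc3c(cc(-c4cc5c(c(O)c4O)O[C@H](c4ccc(O)cc4)[C@H](O)[C@H]5O)c(O)c3O)[C@@H](O)[C@H]2O)cc1 | target

**Count and risks**

Total steps: 18. Longest linear sequence: 14 steps (steps 1–4, 8–13 and 15–18, from 1). Steps 5–7 form a three-step branch from 6, and step 14 is a one-step branch from 15.

Steps most likely to fail:

1. Step 16. Water may outrun the carbonate oxygen at the C4 cation of the Boc half and give the trans carbinol there as well. The free benzylic carbinol of the other half may be oxidised further to the 4-ketone. Acid formed at the anode may ionise the new C4–O bonds or remove the Boc group before it has reacted.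
   Fallback with known chemistry, from 15 and 17 back to 22: bromide 15, in place of its carbonate 16, is coupled with boronate 17 under the conditions of step 15. This gives the twofold-symmetric hexabenzyl bis(2,3-cis-flavan-3-ol) F1. F1 is treated with DDQ (2.2 equiv) in CH2Cl2–H2O at 0 °C, the known C4 hydroxylation of benzylated 2,3-cis-flavan-3-ols, in which water enters trans to the C3 hydroxyl in both halves. This gives the hexabenzyl bis(2,3-cis-3,4-trans-flavan-3,4-diol) F2. A deficit of activated MnO2 in CH2Cl2 oxidises one benzylic C4 carbinol (the C3 carbinols are not benzylic) to the mono-ketone, the 3-hydroxyflavan-4-one F3, with unreacted F2 recovered and resubmitted. NaBH4 in THF–MeOH at −40 °C should then add hydride to the C4 carbonyl axially, anti to the axial C3 hydroxyl, as in the reduction of 2,3-cis-dihydroflavonols to 2,3-cis-3,4-cis diols. This gives 22, and the route is rejoined at step 18.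

2. Step 8. The 2,6-disubstituted aryloxide may attack the allyl iridium intermediate slowly, so that formation of the linear ether, or erosion of enantioselectivity by reversible ionisation of the electron-rich branched ether, takes over.
   Fallback, from 4 and 8 back to 11: alcohol 8 is oxidised with MnO2 in CH2Cl2 to (E)-3-[4-(benzyloxy)phenyl]prop-2-enal F4. Salicylaldehyde 4 and F4 then undergo the amine-catalysed oxa-Michael/aldol condensation (diphenylprolinol trimethylsilyl ether, antipode chosen for the 2R series, 2-nitrobenzoic acid, toluene). This forms O1–C2 and C3=C4 of ring C in one operation, sets C2 through the iminium ion, and gives (2R)-7,8-bis(benzyloxy)-2-[4-(benzyloxy)phenyl]-6-bromo-2H-chromene-3-carbaldehyde F5. Decarbonylation with RhCl(PPh3)3 (1.1 equiv) in toluene at 80 °C removes the formyl group, the carbon monoxide staying on rhodium as RhCl(CO)(PPh3)2, and gives 11, so steps 4, 8 and 9 are bypassed.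

3. Step 18. Hydrogenolytic loss of the benzylic C4 hydroxyls (or opening at O1–C2) may compete with debenzylation, and the free pyrogallol-type product may oxidise in air.
   Fallback, from 22 to 23: tetraol 22 is silylated with Et3SiOTf and 2,6-lutidine in CH2Cl2 to the 3,3',4,4'-tetrakis(triethylsilyl) ether of 22 F6, in which the C4 oxygens are no longer free carbinols. Hydrogenolysis over Pd(OH)2/C in EtOAc removes the six benzyl groups and gives the 3,3',4,4'-tetrakis(triethylsilyl) ether of 23 F7. HF·pyridine buffered with pyridine in THF at 0 °C under argon then removes the four silyl groups to give 23.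

Further compounds
F1 | step 16 | (2R,2'R,3R,3'R)-7,7',8,8'-tetrakis(benzyloxy)-2,2'-bis[4-(benzyloxy)phenyl]-6,6'-bichromane-3,3'-diol (2,3-cis in both halves) | c1ccccc1COc1ccc(cc1)[C@H]1Oc2c(cc(-c3cc4c(c(OCc5ccccc5)c3OCc3ccccc3)O[C@H](c3ccc(OCc5ccccc5)cc3)[C@H](O)C4)c(OCc3ccccc3)c2OCc2ccccc2)C[C@H]1O
F2 | step 16 | (2R,2'R,3R,3'R,4S,4'S)-7,7',8,8'-tetrakis(benzyloxy)-2,2'-bis[4-(benzyloxy)phenyl]-6,6'-bichromane-3,3',4,4'-tetraol (3,4-trans in both halves) | c1ccccc1COc1ccc(cc1)[C@H]1Oc2c(cc(-c3cc4c(c(OCc5ccccc5)c3OCc3ccccc3)O[C@H](c3ccc(OCc5ccccc5)cc3)[C@H](O)[C@H]4O)c(OCc3ccccc3)c2OCc2ccccc2)[C@H](O)[C@H]1O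
F3 | step 16 | hexabenzyl 6,6'-biflavan with a 2,3-cis-3-hydroxy-4-ketone in one half (2R,3S) and a 2,3-cis-3,4-trans diol in the other (2'R,3'R,4'S) | c1ccccc1COc1ccc(cc1)[C@H]1Oc2c(cc(-c3cc4c(c(OCc5ccccc5)c3OCc3ccccc3)O[C@H](c3ccc(OCc5ccccc5)cc3)[C@H](O)[C@H]4O)c(OCc3ccccc3)c2OCc2ccccc2)C(=O)[C@H]1O
F4 | step 8 | (E)-3-[4-(benzyloxy)phenyl]prop-2-enal | O=C/C=C/c1ccc(OCc2ccccc2)cc1
F5 | step 8 | (2R)-7,8-bis(benzyloxy)-2-[4-(benzyloxy)phenyl]-6-bromo-2H-chromene-3-carbaldehyde | c1ccccc1COc1ccc(cc1)[C@H]1Oc2c(C=C1C=O)cc(Br)c(OCc3ccccc3)c2OCc2ccccc2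
F6 | step 18 | 3,3',4,4'-tetrakis(triethylsilyl) ether of 22 | c1ccccc1COc1ccc(cc1)[C@H]1Oc2c(cc(-c3cc4c(c(OCc5ccccc5)c3OCc3ccccc3)O[C@H](c3ccc(OCc5ccccc5)cc3)[C@H](O[Si](CC)(CC)CC)[C@H]4O[Si](CC)(CC)CC)c(OCc3ccccc3)c2OCc2ccccc2)[C@@H](O[Si](CC)(CC)CC)[C@H]1O[Si](CC)(CC)CC
F7 | step 18 | 3,3',4,4'-tetrakis(triethylsilyl) ether of 23 | Oc1ccc([C@H]2Oc3c(cc(-c4cc5c(c(O)c4O)O[C@H](c4ccc(O)cc4)[C@H](O[Si](CC)(CC)CC)[C@H]5O[Si](CC)(CC)CC)c(O)c3O)[C@@H](O[Si](CC)(CC)CC)[C@H]2O[Si](CC)(CC)CC)cc1
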